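If each Z takes one E out of the round for good, the catalyst that works is the charge of E minus the charge of Z, and we count that working catalyst.

| flask | D | E | Z | remark | time |
|---|---|---|---|---|---|
| cedar | 0.15 M (fed, over 2.0 min) | 8 mM | 1.2 mM | run made earlier |  |
| alder | 0.075 M (fed, over 2.0 min) | 8 mM | 0.83 mM | run made earlier |  |
| blue | 0.15 M (fed, over 2.0 min) | 8.0 mM | 0.83 mM |  | 40 min |
| teal | 0.15 M (fed, over 2.0 min) | 12 mM | 0.83 mM |  | 40 min |
| violet | 0.15 M (fed, over 2.0 min) | 15 mM | 0.83 mM |  | 40 min |
| green | 0.15 M (fed, over 2.0 min) | 25 mM | 0.83 mM |  | 40 min |

| run | time / min | L / % | D / % |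
|---|---|---|---|
| cedar | 0.667 | 0 | 32.3 |
| cedar | 1.00 | 0 | 49.3 |
| cedar | 1.33 | 0.7 | 64.4 |
| cedar | 2.50 | 2.2 | 96.0 |
| cedar | 3.00 | 2.5 | 95.3 |
| cedar | 5.00 | 4.8 | 91.3 |
| cedar | 8.00 | 9.8 | 88.3 |
| alder | 1.00 | 0.4 | 49.0 |
| alder | 2.50 | 2.1 | 93.2 |
| alder | 3.00 | 3.5 | 91.9 |
| alder | 5.00 | 8.0 | 86.4 |
| alder | 6.00 | 9.6 | 84.6 |
| alder | 8.00 | 13.5 | 80.4 |

(each reading ± 0.5 percentage points)

- the numbers in the tables scatter with a standard deviation of 0.5 percentage points
- "hardly changes" means that all values lie within two and a half points (for a concentration: within two and a half percent of the largest)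
- percentages count the whole charge, also what has not yet gone in
- no earlier run changes the charge of E; that part of a forecast is a guess

* amount of L at the end, in percent of the D charged for blue, teal, violet, green, in this order
* how that number moves from the first to the last of them (falls, then rises / hardly changes / rises all the way / rises, then falls / falls all the way)

Blue looks nearly like cedar, with the same charges of D and E but less Z. Cedar holds twice the D of alder, and between the late readings it made L at 2.07 mM/min, faster than alder's 1.55 mM/min, but by a factor of just 1.34. Alder's D and L together fall short by 4.57 mM at 8.00 min, against 7.17 mM of working catalyst, and we read that gap as D bound to catalyst. Alder still stands ahead in percent at that time, 13.5% against 9.8%, because the charge divided by the rate is 48.2 min there and 72.4 min in cedar.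

Per working catalyst, these readings give a turnover frequency of 0.305 /min in cedar and 0.217 /min in alder. Blue's [D] starts at cedar's level and sinks toward alder's, so we take the mean, 0.261 /min. With 7.17 mM working, blue gets 80.2 min: the clearing time, the charge of D divided by turnover frequency and working catalyst. After the feed that gives 47.4% L in blue. Teal, violet and green have 51.5 min, 40.6 min and 23.8 min. By these times their [D] should sink below alder's level, where the turnover frequency we read is lower, so we commit to a row that rises, with its later values under what these times say.

The forecast gives 50%, 64%, 72% and 87%, rises all the way, from a reading that differs from ours: “This looks roughly first order in D”.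

The flasks give 48.8%, 69.1%, 79.9% and 93.6%, and the row rises all the way.

    D + E ⇌ J (K = 170 /M, k = 10.4 /M/min)
    J ⇌ E + L (K = 0.541 M, k = 0.379 /min)
    E + Z → X (k = 9360 /M/min)

In blue at 40.0 min, Z stands at 0% of its charge and X holds 10.4% of the catalyst, which leaves J and E together the 89.6% we counted as working. Violet's clearing time of 40.6 min, against blue's 80.2 min, gives 44.3% of the charge from the end of the feed to 20.0 min, and violet's L rose by 44 percentage points over that stretch.

The data stem from a simulated flask on assumed constants; the scatter is artificial.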